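**Retrosynthetic overview** (ring A = methoxy dienone carbocycle, B = dihydropyran, C = spiro cyclohexene, D = isopropyl/methyl cyclohexane)
1. The target comes from decarbonylation of a tetracycle that carries a temporary formyl group on the ring C CH2 next to the spiro carbon.
2. That tetracycle comes from a propargylic alcohol holding only rings A and D, in one flask. The ring A enol oxygen adds to the alkyne (ring B), loss of the carbinol OH gives an O-stabilised allyl cation, and the side-chain aldehyde (as its enamine) makes the spiro C-C bond (ring C).
3. The propargylic alcohol comes from an acetylide and a ketone, joined at the former menthone carbonyl carbon. The alkyne comes from the ring A dione and 4-methylpent-2-enal (organocatalytic Michael addition sets C-4, then alkyne homologation). The ketone comes from (-)-menthone by axial hydrazone alkylation.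
4. Enabling feature: the spiro carbon is both the O-bearing carbon of ring B and the allylic terminus of the ring C alkene (O-C(spiro)-CH=C). The far alkene carbon is the ring C/ring D fusion carbon and maps onto the carbonyl carbon of menthone. O-C-CH=C is therefore the retron of a propargylic alcohol C≡C-C(OH) built on that ketone.
5. Order of ring formation: A (dearomatised benzene ring) and D (bought with menthone), then B, then C last.

Key step: step 10

Assumption: the vinylogous acid of ring A reacts through the oxygen next to the gem-dimethyl carbon. This gives the cross-conjugated 2,5-dienone of the target. The linear 2,4-dienone isomer is taken as less stable, and both forms interconvert through open forms until the C-C bond of step 10 is made.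

Step 1
Reactants: 1 2,4,6-trihydroxybenzaldehyde
Product: 2 2,6-dihydroxy-4-methoxybenzaldehyde
Conditions: MeI (1.0 equiv), K2CO3 (1.0 equiv), acetone, 0 °C to rt
Reagents that add atoms: iodomethane, CI
Why: Williamson O-methylation, in which the two ortho hydroxyls are hydrogen-bonded to the formyl group, so the para hydroxyl is the most acidic and is the one alkylated by one equivalent.

Step 2
Reactants: 2 2,6-dihydroxy-4-methoxybenzaldehyde
Product: 3 2-hydroxy-4-methoxy-3,3,5-trimethyl-6-oxocyclohexa-1,4-diene-1-carbaldehyde
Conditions: MeI (4 equiv), NaOMe (3.3 equiv), MeOH, 0 to 40 °C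
Reagents that add atoms: iodomethane, CI
Why: Alkylative dearomatisation (phenolate C-methylation) of a formylphloroglucinol ether, in which two methyl groups fill the free ring carbons, the third makes one of them quaternary, and a fourth cannot enter because the enol ether double bond is then locked against the quaternary carbon.

Step 3
Reactants: 3 formyl-blocked ring A
Product: 4 5-hydroxy-3-methoxy-2,4,4-trimethylcyclohexa-2,5-dien-1-one
Conditions: 1 M aq NaOH (3 equiv), THF, 60 °C; then 1 M HCl to pH 3, 0 °C
Reagents that add atoms: none
Why: Retro-Claisen deformylation of a hydroxymethylene blocking group, during which the ring stays an enolate in base and so shields the vinylogous methyl ester.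

Step 4
Reactants: 4 ring A dione (enol form); 5 (E)-4-methylpent-2-enal
Product: 7 (4R)-2-hydroxy-4-isopropyl-7-methoxy-6,8,8-trimethyl-2,3,4,8-tetrahydro-5H-chromen-5-one (lactol; anomers), via open-chain aldehyde 6 (not isolated)
Conditions: (R)-α,α-diphenylprolinol trimethylsilyl ether (10 mol %), PhCO2H (10 mol %), CH2Cl2, rt
Reagents that add atoms: none
Why: Iminium-catalysed Michael addition/hemiacetalisation of a cyclic 1,3-dione to an enal (Jørgensen–Hayashi catalyst), in which the diphenyl(silyloxy)methyl group of the (R)-catalyst shields one face of the E-iminium ion and C-4 should form as R.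

Step 5
Reactants: 7 lactol
Product: 8 5-hydroxy-3-methoxy-2,4,4-trimethyl-6-[(3R)-2-methylhex-5-yn-3-yl]cyclohexa-2,5-dien-1-one
Conditions: Ohira–Bestmann reagent (1.3 equiv), K2CO3 (3 equiv), MeOH, 0 °C to rt; pH 4 buffer work-up
Reagents that add atoms: dimethyl (1-diazo-2-oxopropyl)phosphonate, CC(=O)C(=[N+]=[N-])P(=O)(OC)OC
Why: Seyferth–Gilbert homologation acting on ring-chain tautomer 6, where ring A is an enolate in base so that retro-Michael loss would need a dianion and C-4 is kept.

Step 6
Reactants: 9 (-)-menthone
Product: 10 (-)-menthone N,N-dimethylhydrazone (2S,5R; NMe2 turned away from the isopropyl-bearing carbon)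
Conditions: Me2NNH2 (3 equiv), AcOH (5 mol %), 4 Å MS, EtOH, 50 °C
Reagents that add atoms: 1,1-dimethylhydrazine, CN(C)N
Why: Hydrazone condensation under mild acid, in which the trans (diequatorial) arrangement of isopropyl and methyl is the favoured one and should persist.

Step 7
Reactants: 10 menthone dimethylhydrazone; 11 3-bromo-1,1-dimethoxypropane
Product: 13 menthone dimethylhydrazone with an axial 3,3-dimethoxypropyl group at C-6 (2S,5R,6R), via lithium azaenolate 12 (not isolated)
Conditions: LiN(iPr)2 (1.1 equiv), THF, 0 °C; then 11 (1.2 equiv), DMPU, -78 to 0 °C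
Reagents that add atoms: none
Why: Corey–Enders alkylation, in which deprotonation occurs at the CH2 group and the bromide enters axially on the chair with equatorial isopropyl and methyl, so the chain ends trans to isopropyl and cis to methyl (R) and is held axial by allylic 1,3-strain with the syn NMe2 group.

Step 8
Reactants: 13 alkylated hydrazone
Product: 14 (2R,3R,6S)-2-(3,3-dimethoxypropyl)-3-methyl-6-isopropylcyclohexan-1-one
Conditions: Cu(OAc)2 (2 equiv), THF–H2O, pH 7 phosphate buffer, rt
Reagents that add atoms: water, O
Why: Hydrolysis of the dimethylhydrazone promoted by divalent copper at neutral pH, which should spare the acetal and avoid the enolisation that would move the axial chain.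

Step 9
Reactants: 8 ring A alkyne; 14 ring D ketone
Product: 16 tertiary propargylic alcohol joining rings A and D (C-4 R; ring D centres as in 14; carbinol carbon expected S), via dilithio alkynide 15 (not isolated)
Conditions: 8, n-BuLi (2.05 equiv), THF, -78 to -20 °C; LaCl3·2LiCl (0.3 equiv), then 14, -78 °C; aq NH4Cl
Reagents that add atoms: none
Why: 1,2-addition of a lithium acetylide to a ketone with lanthanum assistance against enolisation, where ring A is protected as its enolate and the slim nucleophile should attack axially, anti to the axial side chain, at a carbinol centre that step 10 erases.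

Step 10
Reactants: 16 propargylic alcohol
Product: 19 tetracyclic aldehyde (target skeleton with CHO on the ring C carbon next to the spiro carbon; epimers at that carbon), via enol ether carbinol 17 (not isolated), via oxocarbenium trifluoroacetate 18 (not isolated)
Conditions: Ph3PAuNTf2 (3 mol %), CH2Cl2, 0 °C to rt; then, same flask, (5S)-5-benzyl-2,2,3-trimethylimidazolidin-4-one·CF3CO2H (20 mol %), rt
Reagents that add atoms: none
Why: Proposed new method: Ph3PAuNTf2 (monovalent gold) activates the alkyne for anti 6-exo-dig attack of the ring A enol oxygen at the alkyne carbon remote from the carbinol, which closes ring B and gives Z enol ether 17. The ammonium trifluoroacetate then ionises the tertiary allylic C-OH bond of 17 to the O-stabilised allyl cation 18, and the water set free is what unmasks the acetal, so the aldehyde and its enamine appear only after the alkyne is consumed. The enamine carbon attacks the oxocarbenium carbon in a 6-(enolexo)-exo-trig closure (ring C), which makes the spiro C-C bond and leaves the alkene between the former alkyne CH and the former menthone carbonyl carbon. The closest known reaction types are the gold-catalysed O-cyclisation of alkynyl 1,3-diones, the alcohol-assisted gold Meyer–Schuster rearrangement (same cation) and the amine/acid dual-catalysed addition of aldehydes to cyclic oxocarbenium ions from chromene acetals, whereas their merger and intramolecular use are new. The spiro carbon is set by two elements that agree, since ring D allows only the half-chair that keeps its C-CH(CH3) bond pseudo-equatorial (which fixes the cation face the chain can reach), and allylic 1,3-strain favours the rotamer with the ring B oxygen rather than the CH2 turned inward, which places the C-4 isopropyl group on the face away from the incoming carbon, while the formyl-bearing carbon forms without control and is erased in step 11. The needed selectivities are attack at the oxocarbenium carbon rather than the tertiary allyl terminus (that would give a four-membered ring), the alkene geometry (the cation isomerises and only the isomer with the cation carbon cis to the chain-bearing ring D carbon can close), O- over C-cyclisation at gold (the C-attack site adjoins the quaternary carbinol), and survival of β-oxy aldehyde 19 (the bulky amine should no longer form an enamine with this α-branched, neopentyl-type product).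

Step 11
Reactants: 19 tetracyclic aldehyde
Product: 20 target CNP0194760.3 (spiro carbon S; C-4 R; ring D: CH-iPr S, CH-CH3 R, ring-fusion CH R)
Conditions: RhCl(PPh3)3 (1.1 equiv), degassed toluene, 110 °C
Reagents that add atoms: none
Why: Tsuji–Wilkinson decarbonylation under neutral conditions removes the activating formyl group, turns its carbon of attachment into the ring C CH2 and touches no remaining stereocentre.

**Compound list**
1 | 2,4,6-trihydroxybenzaldehyde | Oc1cc(O)c(C=O)c(O)c1 | starting material
2 | 2,6-dihydroxy-4-methoxybenzaldehyde | COc1cc(O)c(C=O)c(O)c1 | intermediate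
3 | 2-hydroxy-4-methoxy-3,3,5-trimethyl-6-oxocyclohexa-1,4-diene-1-carbaldehyde | O=CC1=C(O)C(C)(C)C(OC)=C(C)C1=O | intermediate
4 | 5-hydroxy-3-methoxy-2,4,4-trimethylcyclohexa-2,5-dien-1-one | COC1=C(C)C(=O)C=C(O)C1(C)C | intermediate
5 | (E)-4-methylpent-2-enal | CC(C)/C=C/C=O | starting material
6 | (3R)-3-(2-hydroxy-4-methoxy-3,3,5-trimethyl-6-oxocyclohexa-1,4-dien-1-yl)-4-methylpentanal | COC1=C(C)C(=O)C([C@H](CC=O)C(C)C)=C(O)C1(C)C | intermediate
7 | (4R)-lactol of 6 (anomeric centre open) | COC1=C(C)C(=O)C2=C(OC(O)C[C@@H]2C(C)C)C1(C)C | intermediate
8 | ring A alkyne, (3R)-2-methylhex-5-yn-3-yl side chain | COC1=C(C)C(=O)C([C@H](CC#C)C(C)C)=C(O)C1(C)C | intermediate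
9 | (-)-menthone, (2S,5R) | O=C1[C@H](C(C)C)CC[C@@H](C)C1 | starting material
10 | (-)-menthone N,N-dimethylhydrazone | CN(C)/N=C1/[C@H](C(C)C)CC[C@@H](C)C1 | intermediate
11 | 3-bromo-1,1-dimethoxypropane | BrCCC(OC)OC | starting material
12 | lithium azaenolate of 10 | CN(C)N([Li])C=1[C@H](C(C)C)CC[C@@H](C)C=1 | intermediate
13 | 6-axially alkylated hydrazone (2S,5R,6R) | CN(C)/N=C1/[C@H](C(C)C)CC[C@@H](C)[C@H]1CCC(OC)OC | intermediate
14 | (2R,3R,6S)-2-(3,3-dimethoxypropyl)-3-methyl-6-isopropylcyclohexan-1-one | O=C1[C@H](C(C)C)CC[C@@H](C)[C@H]1CCC(OC)OC | intermediate
15 | dilithio derivative of 8 (enolate and alkynide) | [Li]C#CC[C@H](C(C)C)C1=C(O[Li])C(C)(C)C(OC)=C(C)C1=O | intermediate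
16 | propargylic alcohol joining rings A and D | COC1=C(C)C(=O)C([C@H](CC#C[C@]2(O)[C@H](C(C)C)CC[C@@H](C)[C@H]2CCC(OC)OC)C(C)C)=C(O)C1(C)C | intermediate
17 | (Z)-2-alkylidene dihydropyran carbinol (ring B closed) | COC1=C(C)C(=O)C2=C(O/C(=C\[C@]3(O)[C@H](C(C)C)CC[C@@H](C)[C@H]3CCC(OC)OC)C[C@@H]2C(C)C)C1(C)C | intermediate
18 | alkenyl oxocarbenium trifluoroacetate with free aldehyde | COC1=C(C)C(=O)C2=C([O+]=C(/C=C3/[C@H](C(C)C)CC[C@@H](C)[C@H]3CCC=O)C[C@@H]2C(C)C)C1(C)C.[O-]C(=O)C(F)(F)F | intermediate
19 | tetracyclic aldehyde (formyl-bearing carbon open) | COC1=C(C)C(=O)C2=C(O[C@]3(C=C4[C@H](C(C)C)CC[C@@H](C)[C@H]4CC3C=O)C[C@@H]2C(C)C)C1(C)C | intermediate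
20 | CNP0194760.3 | COC1=C(C)C(=O)C2=C(O[C@]3(C=C4[C@H](C(C)C)CC[C@@H](C)[C@H]4CC3)C[C@@H]2C(C)C)C1(C)C | target

Total step count: 11. Longest linear sequence: 8 (steps 1–5, 9–11).

**Steps most likely to fail**

1. Step 10 (Proposed new method).
   - What may go wrong: the other ring A oxygen may engage. The cation may lose a proton toward ring D, which would scramble the two ring D centres flanking the alkene. The C-C closure may be too slow. The ring B oxygen may undergo β-elimination from the product on long exposure.
   - Fallback (known chemistry, events separated, nucleophile pre-formed), starting from 16: Ph3PAuNTf2 (2 mol %) with pyridinium p-toluenesulfonate in wet THF carries out the Meyer–Schuster rearrangement and acetal hydrolysis to the hemiketal aldehyde F1. TBSOTf/Et3N (CH2Cl2, -78 to 0 °C) converts it into the silyl ketal silyl enol ether F2. Catalytic TMSOTf at -78 °C then closes ring C by a Mukaiyama-type addition of the silyl enol ether to the ketal-derived oxocarbenium ion. This returns to the route at 19.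

2. Step 11.
   - What may go wrong: CO extrusion may be slow at an aldehyde flanked by a quaternary carbon, and β-elimination or alkene migration may occur on prolonged heating.
   - Fallback, starting from 19: Pinnick oxidation (NaClO2, NaH2PO4, 2-methylbut-2-ene, t-BuOH/H2O) gives the carboxylic acid F3. Photoredox hydrodecarboxylation (9-mesityl-10-methylacridinium tetrafluoroborate, PhSSPh, iPr2NEt, CF3CH2OH, blue light, rt) replaces CO2H by H through the secondary radical. This returns to the route at 20.

3. Step 7.
   - What may go wrong: facial selectivity of the alkylation may be poor, the bromide may undergo elimination, or the axial chain may move later.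
   - Fallback (thermodynamic instead of kinetic control), starting from 9: direct alkylation of the kinetic lithium enolate (LiN(iPr)2, THF, -78 °C, then 11, DMPU) gives mainly the equatorial epimer ketone F4. Condensation with Me2NNH2 gives the hydrazone F5. Acid-catalysed equilibration through the ene-hydrazine should move the chain to the axial position, because an equatorial group next to a syn NMe2 suffers allylic 1,3-strain. This returns to the route at 13.

**Further compounds**
F1 | step 10 | hemiketal aldehyde (2-hydroxy-2-alkenyl dihydropyran, free side-chain aldehyde) | COC1=C(C)C(=O)C2=C(OC(O)(/C=C3/[C@H](C(C)C)CC[C@@H](C)[C@H]3CCC=O)C[C@@H]2C(C)C)C1(C)C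
F2 | step 10 | silyl ketal silyl enol ether (bis-TBS derivative of F1) | COC1=C(C)C(=O)C2=C(OC(O[Si](C)(C)C(C)(C)C)(/C=C3/[C@H](C(C)C)CC[C@@H](C)[C@H]3CC=CO[Si](C)(C)C(C)(C)C)C[C@@H]2C(C)C)C1(C)C
F3 | step 11 | tetracyclic carboxylic acid | COC1=C(C)C(=O)C2=C(O[C@]3(C=C4[C@H](C(C)C)CC[C@@H](C)[C@H]4CC3C(O)=O)C[C@@H]2C(C)C)C1(C)C
F4 | step 7 | equatorial epimer of 14 | O=C1[C@H](C(C)C)CC[C@@H](C)[C@@H]1CCC(OC)OC
F5 | step 7 | N,N-dimethylhydrazone of F4 | CN(C)N=C1[C@H](C(C)C)CC[C@@H](C)[C@@H]1CCC(OC)OC
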